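(The earlier runs and the new flask are simulated with made-up constants.)

Time was where I began when you asked for a quick number and offered your hunch that the dosed flask would beat the others.

| flask | starting material | free catalyst | remark | time |
|---|---|---|---|---|
| teal | 0.20 M | 16 mM | run made earlier |  |
| violet | 0.20 M | 8 mM | run made earlier |  |
| blue | 0.20 M | 32 mM | run made earlier |  |
| Saturday's | 0.20 M (fed, over 3.20 h) | 16 mM | a stirred flask in which starting material is dosed at a steady rate over 3.20 h without added volume, worked up at 4.0 h | 4.0 h |
| Thursday's | 0.20 M | 16 mM | a single well-mixed tank run continuously and read at steady state, 4.0 h in it on average |  |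
| Tuesday's | 0.20 M | 16 mM | a single well-mixed tank run continuously and read at steady state, 40.0 h in it on average |  |
| Friday's | 0.20 M | 16 mM | a closed flask charged with all of it at once and left for 4.0 h | 4.0 h |

- teal (time / h: product / %, starting material / %): 1.00: 17.0, 76.5; 2.00: 32.8, 61.5; 3.00: 47.9, 45.2; 4.00: 60.8, 32.9
- violet (time / h: product / %, starting material / %): 0.333: 3.7, 94.1; 0.833: 7.7, 89.9; 1.50: 13.0, 84.0; 2.50: 21.1, 73.7
- blue (time / h: product / %, starting material / %): 0.333: 7.8, 78.3; 0.833: 25.8, 60.2; 1.50: 48.1, 41.9; 2.50: 68.5, 21.1

(standard deviation of a reading: 1 percentage point)

- the stated concentrations are those of everything mixed, before any reaction; amounts are the same in each set-up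
- steps that have been proposed: starting material + free catalyst -> catalyst intermediate; catalyst intermediate <-> free catalyst + product
- the feed brings no volume worth counting
- the earlier runs were made in a closed, stirred flask

1. the set-up with the highest amount of product at the outlet or at the end, in percent of the starting material put in ("none" if the first two lie within 2 percentage points) (Saturday's / Thursday's / Tuesday's / Friday's / none)
2. amount of product at the outlet or at the end, in percent of the starting material put in, Saturday's
3. amount of product at the outlet or at the end, in percent of the starting material put in, Thursday's
4. amount of product at the outlet or at the end, in percent of the starting material put in, Tuesday's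
5. amount of product at the outlet or at the end, in percent of the starting material put in, Friday's

In the proposed steps, starting material takes up free catalyst as catalyst intermediate, which then gives product and free catalyst back. I worked with the fraction left and not with the fraction made. In the teal run the fraction of starting material left fell from 76.5% at 1.00 h to 32.9% at 4.00 h, close to a straight line. I called that slope the drain pace, the fraction of the charge cleared per hour at this catalyst loading, and read it as 0.145 h⁻¹.

Multiplied by the hours, the pace gave me a budget in charges. It was 0.581 for each set-up lasting 4.0 h, on average in Thursday's tank, but 5.81 for Tuesday's tank, which was above the single charge. Dosing added no hours to Saturday's budget, so I did not share your hunch, and I put Tuesday's first. My budget ranked the flasks but gave no product figure of its own.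

The forecast gave 46% for Saturday's, 49.5% for Thursday's, 91.5% for Tuesday's and 61% for Friday's, with Tuesday's best. Of dosing it said “so the catalyst is underused”.

The flasks gave 46.5%, 50.1%, 90.8% and 60.2% in that order, and Tuesday's was best.

    starting material + free catalyst → catalyst intermediate (k = 71.5 M⁻¹ h⁻¹)
    catalyst intermediate ⇌ free catalyst + product (K = 0.173 M, k = 2.78 h⁻¹)

Taken together, the back-mixing and the longer stay carried Tuesday's tank to 90.8%, against 60.2% without them, but that tank did not spend its budget at the drain pace. At a fraction left of 4.75%, it made product at 0.0227 h⁻¹, slower than the 0.145 h⁻¹ of the teal run. Even so, hours were part of what held Saturday's flask down. It stood at 46.5% after 4.0 h, and left for 40.0 h, a budget of 5.80 charges like Tuesday's, it reached 95.8%.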